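Ring A is the benzene ring, ring B the lactone, and C1' to C11' the side chain counted from C3.

**Plan**
1. Retrosynthesis: 8-OH is masked as OMe. The side chain is cut at C1'–C2' (as an alkene, cross metathesis). Ring B is then cut at C4–C4a and O2–C3 together, leaving 2,4-dimethoxybenzoic acid and buta-1,3-diene. The alkenol is cut at C4'–C5' into (S)-2-pentyloxirane and a butenyl Grignard reagent.
2. Forward: alkenol 4 is made in two steps, and ring B is annulated onto ring A in one oxidative C–H/O–H (4+2) event. Cross metathesis joins the halves, then hydrogenation and chelation-directed 8-O-demethylation finish.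
3. Enabling feature: the C1 carboxyl group on C8a has one ortho neighbour blocked by oxygen (C8) and one free (C4a–H). It can therefore first direct palladation of C4a and then act as the O2 nucleophile. C4, C3, C1' and C2' are the four carbons of butadiene.
4. Helper: the second alkene (C1'=C2') turns the alkylpalladium at C3 into an η3-allyl, which prevents β-hydride loss. It then serves as the metathesis handle and is removed by hydrogenation.
5. Stereochemistry: C6' (S) comes from hydrolytic kinetic resolution of the epoxide and is carried unchanged. C3 comes from the chiral amino acid ligand on palladium in the key step (3S in the vinyl lactone equals 3R after saturation, same geometry).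

Key step: step 3

Assumption: one enantiomer of the N-acetyl-tert-leucine ligand leads to (3S)-7. The sense of induction is to be established on the first run.

**Step 1**
Reactants: 1 rac-2-pentyloxirane (1,2-epoxyheptane)
Product: 2 (S)-2-pentyloxirane
Conditions: (S,S)-(salen)Co(OAc) (0.5 mol%; salen = N,N'-bis(3,5-di-tert-butylsalicylidene)cyclohexane-1,2-diaminate), H2O (0.55 equiv), neat, 0 °C to rt; distillation
Reagents that add atoms: none
Why: Jacobsen hydrolytic kinetic resolution: the (S,S)-catalyst hydrates the (R)-epoxide far faster than the (S)-epoxide, so that unreacted (S)-2, which holds the future C6' stereocentre, should be left in high enantiomeric purity and is distilled from the diol.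

**Step 2**
Reactants: 2 (S)-2-pentyloxirane; 3 but-3-enylmagnesium bromide
Product: 4 (S)-undec-1-en-6-ol
Conditions: 3 (1.3 equiv), CuI (10 mol%), THF, −30 to 0 °C; aqueous work-up
Reagents that add atoms: none
Why: Copper-catalysed SN2 opening of a terminal epoxide by a Grignard reagent at the unsubstituted carbon, which does not touch the C–O bond of the stereocentre, so that the (S) configuration is retained.

**Step 3**
Reactants: 5 2,4-dimethoxybenzoic acid; 6 buta-1,3-diene
Product: 7 (3S)-6,8-dimethoxy-3-vinylisochroman-1-one
Conditions: Pd(OAc)2 (10 mol%), N-acetyl-tert-leucine (20 mol%; whichever enantiomer delivers (3S)-7), KOAc (1 equiv), 2,5-dimethyl-1,4-benzoquinone (1.5 equiv), 6 (5 equiv, toluene solution), (CF3)2CHOH, 70 °C, sealed tube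
Reagents that add atoms: none
Why: Proposed new method: the potassium carboxylate of 5 guides amino-acid-ligated divalent palladium to concerted metalation-deprotonation of its only free ortho C–H, butadiene inserts into the aryl–Pd bond so that the aryl carbon (C4a) bonds to a terminal CH2 (C4), the resulting η3-allylpalladium is attacked at its internal carbon (C3) by the same carboxylate oxygen (O2), and the quinone takes zerovalent palladium back to divalent palladium. The closest known reaction types are the oxidative (4+2) annulation of N-alkoxybenzamides with 1,3-dienes under divalent palladium (racemic, and enantioselective on heteroaryl amides), the Larock heteroannulation of 1,3-dienes by ortho-functionalised aryl halides, the amino-acid-accelerated ortho C–H alkylation of potassium benzoates in (CF3)2CHOH, whose base, ligand and solvent are copied here, and the amino-acid-controlled enantioselective annulation of benzylic triflamides with allenes through allylpalladium intermediates; what is new is the enantioselective form on a free benzoic acid. Ring B closes in the 6-exo mode at the allyl unit, giving the six-membered lactone with an exocyclic vinyl group rather than the eight-membered lactone that attack at the distal CH2 would give. C3 is controlled by the chiral amino acid ligand alone: since the distal allyl terminus from butadiene is an unsubstituted CH2, the two diastereomeric allyl complexes should interconvert by η3-η1-η3 slippage faster than they close, so that the configuration is decided in the C–O bond-forming step next to the tert-butyl group of the ligand. The step needs ortho C–H cleavage rather than palladation at the electron-rich C3 and C5 of 5 (secured by chelation to the carboxylate and by the 2-OMe group that blocks the second ortho site), allyl capture rather than β-hydride elimination (secured by the η3 binding that the second alkene provides and by the carboxylate held next to it), and retention of CO2 (no silver or copper salt, no DMSO, moderate temperature). The allylic lactone should keep its configuration because zerovalent palladium, which could re-ionise it, is intercepted by the quinone, and the excess of diene shields the vinyl group of 7 from a second arylation.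

**Step 4**
Reactants: 7 (3S)-6,8-dimethoxy-3-vinylisochroman-1-one; 4 (S)-undec-1-en-6-ol
Product: 8 (3S)-3-[(1E,6S)-6-hydroxyundec-1-en-1-yl]-6,8-dimethoxyisochroman-1-one
Conditions: second-generation Grubbs catalyst (5 mol%), 4 (2 equiv), CH2Cl2, 40 °C
Reagents that add atoms: none
Why: Olefin cross metathesis between a fast-reacting terminal alkene (4, type 1) and a slower secondary allylic ester alkene (7, type 2), a pairing that favours the cross product over both homodimers, tolerates the free alcohol and the lactone, touches no stereocentre, and whose E/Z outcome is irrelevant since the alkene is saturated next.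

**Step 5**
Reactants: 8 (3S)-3-[(1E,6S)-6-hydroxyundec-1-en-1-yl]-6,8-dimethoxyisochroman-1-one
Product: 9 (3R)-3-[(6S)-6-hydroxyundecyl]-6,8-dimethoxyisochroman-1-one
Conditions: H2 (1 atm), Rh/Al2O3 (5 wt% Rh), EtOAc, rt
Reagents that add atoms: none
Why: Heterogeneous catalytic hydrogenation, with rhodium on alumina chosen over palladium because it should saturate the disubstituted alkene with little allylic C–O hydrogenolysis or double-bond migration towards C3, so that the geometry at C3 is kept (the descriptor changes from S to R only through the CIP ranking of the side chain).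

**Step 6**
Reactants: 9 (3R)-3-[(6S)-6-hydroxyundecyl]-6,8-dimethoxyisochroman-1-one
Product: 10 (3R)-8-hydroxy-3-[(6S)-6-hydroxyundecyl]-6-methoxyisochroman-1-one (target)
Conditions: BCl3 (3 equiv, 1 M in CH2Cl2), CH2Cl2, −78 to 0 °C; then H2O
Reagents that add atoms: none
Why: Chelation-directed Lewis acid cleavage of an aryl methyl ether: BCl3 bridges the lactone C=O and the peri 8-OMe in a six-membered chelate and chloride removes that methyl group, the 6-OMe cannot chelate and should stay, the carbinol is held as a borate ester at low temperature and is freed on aqueous work-up, and neither stereocentre is involved.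

**Compound list**
1 | rac-2-pentyloxirane | CCCCCC1CO1 | starting material
2 | (S)-2-pentyloxirane | CCCCC[C@H]1CO1 | intermediate
3 | but-3-enylmagnesium bromide | C=CCC[Mg]Br | starting material
4 | (S)-undec-1-en-6-ol | CCCCC[C@H](O)CCCC=C | intermediate
5 | 2,4-dimethoxybenzoic acid | COc1ccc(C(=O)O)c(OC)c1 | starting material
6 | buta-1,3-diene | C=CC=C | starting material
7 | (3S)-6,8-dimethoxy-3-vinylisochroman-1-one | C=C[C@@H]1Cc2cc(OC)cc(OC)c2C(=O)O1 | intermediate
8 | (3S)-3-[(1E,6S)-6-hydroxyundec-1-en-1-yl]-6,8-dimethoxyisochroman-1-one | CCCCC[C@H](O)CCC/C=C/[C@@H]1Cc2cc(OC)cc(OC)c2C(=O)O1 | intermediate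
9 | (3R)-3-[(6S)-6-hydroxyundecyl]-6,8-dimethoxyisochroman-1-one | CCCCC[C@H](O)CCCCC[C@@H]1Cc2cc(OC)cc(OC)c2C(=O)O1 | intermediate
10 | (3R)-8-hydroxy-3-[(6S)-6-hydroxyundecyl]-6-methoxyisochroman-1-one | CCCCC[C@H](O)CCCCC[C@@H]1Cc2cc(OC)cc(O)c2C(=O)O1 | target

Total step count: 6. Longest linear sequence: 5 (steps 1, 2, 4, 5, 6).

**Steps most likely to fail**

**Step 3.**
- C–H palladation may be slower than direct acyloxypalladation of the diene, or slower than cycloaddition between diene and quinone. Oxidant and diene would then be used up unproductively.
- The allyl intermediate may lose a benzylic β-hydrogen.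
- The electron-rich acid may undergo decarboxylative palladation.
- The small ligand may discriminate the two allyl faces poorly. Recrystallisation of 7 would be the place to raise its enantiomeric purity.

The fallback uses known chemistry only. It sets out from 2 and 5 and comes back to the route at 9. Epoxide 2 is opened with hex-5-enylmagnesium bromide and CuI to give (S)-tridec-12-en-6-ol F1. mCPBA converts this into (6S)-11-(oxiran-2-yl)undecan-6-ol F2 as a mixture of oxirane epimers. A second hydrolytic kinetic resolution with (R,R)-(salen)Co(OAc) leaves (6S)-11-[(2R)-oxiran-2-yl]undecan-6-ol F3.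

The known ortho C–H alkylation of potassium benzoates with terminal epoxides is then applied (Pd(OAc)2, N-acetyl-tert-leucine, KOAc, (CF3)2CHOH, 75 °C). It joins 5 and F3 at the epoxide CH2 and lactonises in the same flask to 9, with retention at the carbinol carbon. In this variant the ring oxygen comes from the epoxide, C3 comes from the resolution, and steps 4 and 5 are not needed.

**Step 4.**
- The allylic ester alkene may engage the catalyst slowly, so that homodimerisation of 4 dominates.
- Ruthenium hydrides may move the double bonds.

The fallback sets out from 2 and 7 and comes back at 9. Epoxide 2 is opened with lithium acetylide–ethylenediamine complex in DMSO to give (S)-non-1-yn-4-ol F4. Hydrozirconation with Cp2Zr(H)Cl (one extra equivalent for the OH group) and iodinolysis with I2 give (1E,4S)-1-iodonon-1-en-4-ol F5. Vinyl lactone 7 is hydroborated at its terminal carbon with 9-BBN-H to give (3R)-3-[2-(9-borabicyclo[3.3.1]nonan-9-yl)ethyl]-6,8-dimethoxyisochroman-1-one F6.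

F6 is used directly in a B-alkyl Suzuki–Miyaura coupling with F5 (PdCl2(dppf), Cs2CO3, DMF/THF/H2O, rt). The product is (3R)-3-[(3E,6S)-6-hydroxyundec-3-en-1-yl]-6,8-dimethoxyisochroman-1-one F7. Hydrogenation under the conditions of step 5 gives 9.

**Step 6.**
- Both aryl methyl ethers may be cleaved.
- The free carbinol may suffer substitution or elimination through its dichloroborinate.

The fallback sets out from 9 and comes back at 10. The carbinol is first acetylated (Ac2O, pyridine, DMAP) to give (3R)-3-[(6S)-6-acetoxyundecyl]-6,8-dimethoxyisochroman-1-one F8. BCl3 at −78 °C then removes only the chelated methyl group and gives (3R)-3-[(6S)-6-acetoxyundecyl]-8-hydroxy-6-methoxyisochroman-1-one F9. Methanolysis of the acetate (K2CO3, MeOH, rt) follows, and acidification re-closes any opened lactone to give 10.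

**Further compounds**
F1 | step 3 | (S)-tridec-12-en-6-ol | CCCCC[C@H](O)CCCCCC=C
F2 | step 3 | (6S)-11-(oxiran-2-yl)undecan-6-ol, both oxirane epimers | CCCCC[C@H](O)CCCCCC1CO1
F3 | step 3 | (6S)-11-[(2R)-oxiran-2-yl]undecan-6-ol | CCCCC[C@H](O)CCCCC[C@@H]1CO1
F4 | step 4 | (S)-non-1-yn-4-ol | CCCCC[C@H](O)CC#C
F5 | step 4 | (1E,4S)-1-iodonon-1-en-4-ol | CCCCC[C@H](O)C/C=C/I
F6 | step 4 | (3R)-3-[2-(9-borabicyclo[3.3.1]nonan-9-yl)ethyl]-6,8-dimethoxyisochroman-1-one | C1CC2CCCC(C1)B2CC[C@@H]1Cc2cc(OC)cc(OC)c2C(=O)O1
F7 | step 4 | (3R)-3-[(3E,6S)-6-hydroxyundec-3-en-1-yl]-6,8-dimethoxyisochroman-1-one | CCCCC[C@H](O)C/C=C/CC[C@@H]1Cc2cc(OC)cc(OC)c2C(=O)O1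
F8 | step 6 | (3R)-3-[(6S)-6-acetoxyundecyl]-6,8-dimethoxyisochroman-1-one | CCCCC[C@H](OC(C)=O)CCCCC[C@@H]1Cc2cc(OC)cc(OC)c2C(=O)O1
F9 | step 6 | (3R)-3-[(6S)-6-acetoxyundecyl]-8-hydroxy-6-methoxyisochroman-1-one | CCCCC[C@H](OC(C)=O)CCCCC[C@@H]1Cc2cc(OC)cc(O)c2C(=O)O1
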